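## Structural features

The target is an unsymmetrical dimer of two 5-hydroxychroman-4-one units joined by one biaryl bond between C6 and C6'; each of these carbons lies ortho to a hydrogen-bonded phenol (on C5, C5') and para to the ring oxygen. Each heterocycle has a fully substituted C2 that carries a methyl ester and a four-carbon chain. In one half the chain is closed as a cis-3-methyl-γ-butyrolactone (the oxygen on C9' acylated by C12'); in the other it is the free γ-hydroxy acid (C9–OH, C12 acid). C2, C9 and C10 are contiguous stereocentres, and both halves have the same 2S,9R,10S arrangement with the C9 oxygen and the C10 methyl group syn, so the halves differ only in whether the chain is lactonised. The chromanones are fragile towards base, which opens O1–C2 by retro-oxa-Michael reaction through the C3 enolate and recloses it with loss of the C2 configuration. The hydroxy acid is fragile towards acid, which lactonises it to the symmetrical bis-lactone, and the methyl esters and the lactone do not survive hydroxide. The real difficulty is to unite two almost identical, base-sensitive halves through a biaryl bond flanked by oxygen on both rings while keeping their chain termini different; any symmetrical dimerisation would need a later desymmetrisation with no handle for selectivity. The key step uses the fact that ring A of the open-chain half (C4a, C5, C6, C7, C8, C8a) is attached to its heterocycle only through C4a–C8a and carries the other half at C6 next to oxygen at C5. Without ring A, what remains is a monocyclic 2,3-dihydro-4H-pyran-4-one whose C4a=C8a enone bond is a polarised two-carbon partner for a 1-silyloxy-2-aryl diene carried by the finished lactone half.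

## Logic of the disconnections

34 is cut back to 33 at the two O–CH2Ph bonds (the ether on O9 and the ester on C12), and 33 to 32 at the two aryl O–Si bonds. The reason is the lability of the hydroxy acid: it should appear only in the last step, from a neutral hydrogenolysis that frees O9 and the C12 acid together, so that a γ-hydroxy ester, which would lactonise at once, never exists. The skeleton is not simplified, but every compound before 34 is neutral and fully protected. The forward steps must leave the two aryl ketones alone and the desilylation must be buffered.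

In 32 ring A is removed by cutting C8–C8a and C4a–C5, which leaves 15 and 30. Ring A hangs on the rest of its half only through C4a–C8a, which is an enone double bond in 15, and its C5-oxygen/C6-aryl pattern is that of a 1-oxy-2-aryl diene. The gain is large: the biaryl bond is never made as such, the two halves arrive complete, enantiopure and differently terminated, and no base is used. The forward step must be a formal [4+2] addition with the pairing C8 to C8a and C5 to C4a, tolerant of esters, a lactone, a ketone and benzyl groups, followed by a dehydrogenation that keeps the C5 oxygen.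

30 is cut at the bond between C6' and the central diene carbon, giving 25 and 29; 29 goes back to 28 by removal of the silyl group and 28 to 26 by removal of bromine. Forming the silyl dienol ether on the four-carbon piece is a deliberate change of design: silyl triflate and amine applied to an enal already attached to the chromanone would also silylate the C4' ketone, and that enol silane would compete as a nucleophile in the key step. The gain is that the heterocycle sees only a neutral cross-coupling. The coupling must work without base or fluoride and keep the alkene geometry and both silyl ethers.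

25 is traced to 24 (C–Sn), 24 to 23 (O–Si) and 23 to 22 (C–I). C6' is ortho to the chelated phenol and is the innate site of electrophilic halogenation. The phenol is capped before the diene exists, because at that stage any enol silane formed at C4' can still be hydrolysed harmlessly. This leads back to 22, which has no handle on the arene. The forward iodination must be a single substitution at C6' and not at C8'.

22 is traced to 21 by removing the hydrogens on C10' and C11'; 21 is cut at C2'–C9' into 19 and 20; 19 is cut at C2'–C3' and O1'–C2' into 16 and 17. C2'–C9' joins the nucleophilic γ-carbon of a butenolide to the electrophilic C2' of a chromone ester and sets C2' and C9' together; C10' then follows from C9' by hydrogenation from the open face. Three stereocentres come from flat, achiral precursors in two steps. The catalyst must fix the absolute configuration at C2' and its relation to C9'.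

15 is cut at C2–C3 and O1–C8a into 12 and 13, the ketone of 12 acting as heterodienophile. C2 is a tertiary ether carbon next to an ester, which is the carbon of a 2-oxo ester, and a 1,2-dicarbonyl unit is a two-point ligand for a chiral Lewis acid. The heterocycle and the quaternary centre arise in one step from an acyclic compound. The catalyst must override or cooperate with the resident C9 centre.

In 12 the C1–C2 dicarbonyl unit is traced to the alkyne carbons of 11, and 11 to 10 by exchange of bromine for silicon. A 2-oxo ester next to an oxygen-bearing stereocentre is too enolisable to carry, whereas an alkyne is inert and has the right oxidation level. The benzyl ester is then the only ester present during the earlier steps, so no ester differentiation is needed. The oxidation must stop at the dicarbonyl level and must not epimerise C9.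

10 is traced to 9 (ester O–CH2Ph), 9 to 7 (oxidation level of C12), 7 to 5 (C12–O) and 5 to 4 (O9–CH2Ph). The order is the point: O9 is benzylated while C12 is still an alkene carbon, so a 9-hydroxy-12-carbonyl compound, which would lactonise, is never formed. This reduces the side chain to 4. The hydroboration must choose the vinyl group over the silylalkyne.

4 is cut at C9–C10 into 1 and 2. The syn oxygen/methyl pattern is the signature of a (Z)-crotyl transfer to an aldehyde, which sets both stereocentres at once. The starting materials are achiral three- and four-carbon compounds. The reagent must control the face of an ynal.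

## Other disconnections considered

Alternative 1: The cut is at both aryl–acyl bonds, C4–C4a and C4'–C4a', of a biaryl that already exists. In the forward sense 4,4'-difluoro-2,2'-bis(methoxymethoxy)biphenyl A3 would be lithiated twice between fluorine and the acetal oxygen. Each aryllithium would open the enantiopure β-lactone A2 at its acyl carbon and release the C2 tertiary alkoxide, giving the bis(β-hydroxy ketone) A1; two alkoxide-for-fluoride SNAr closures would then form both pyranone rings.
- In its favour: the hindered biaryl bond is made first on a simple arene, and both quaternary centres come from one building block. Acyl opening of β-lactones by organolithiums and SNAr ring closure are known reaction types, so on precedent this plan is better than the chosen one.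
- Against it here: the plan is two-directional, so both halves emerge identical (open chains, C12 at the alcohol level), whereas the target needs one lactone and one hydroxy acid. The late oxidation and one-sided lactonisation have nothing to distinguish the two ends.
- Mechanism: an ortho-fluoro aryllithium can lose LiF to an aryne, the ketone formed is more electrophilic than the lactone, the methyl ester competes, and a tertiary aldol may undergo retro-aldol cleavage under the basic SNAr conditions.
- Step economy: the count would be similar, but redox adjustment of two chain ends after the union adds late steps. The chosen plan joins two halves that already differ.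

Alternative 2: The cut is the O1–C2 bond. In the forward sense a phenol of the 2,6-dihydroxyaryl enone A5 would add to the ester-bearing alkene carbon. Both alkene isomers would converge on the chromanone lactone A4, which has the same structure as 22.
- In its favour: the arene comes from the simplest starting material, the conditions are mild, and the alkene geometry need not be controlled. As a ring closure it is of a well-known type, and on reliability it is at least the equal of the chosen key step.
- Against it here: C2 is set by induction from C9 in a reversible addition, and the same reversibility later threatens C2. The closure gives only a monomer, so the biaryl bond and the pairing of two different halves remain, to be solved by cross-coupling of one halogenated and one metallated ortho-oxygenated chromanone.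
- Comparison: the per-monomer step count is similar to steps 9–11. The riskiest operation moves to a hindered biaryl coupling, which is a known reaction type, whereas the chosen plan avoids aryl–aryl coupling altogether.

Key step: step 18

Assumption: the sense of induction of the chiral reagents in steps 1, 8 and 10 is taken from the usual transition-state models of these reagent classes; if one proves opposite, the antipodal reagent or ligand is used with no other change.

Assumption: the biaryl axis has only one non-hydrogen ortho substituent on each ring, so no stable atropisomers are expected and none is specified.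

## Route

Step 1
Reactants: 1 3-(trimethylsilyl)prop-2-ynal; 2 (Z)-but-2-ene
Product: 4 (3R,4S)-4-methyl-1-(trimethylsilyl)hex-5-en-1-yn-3-ol, via borinate ester 3 (not isolated)
Conditions: 2, n-BuLi, KOt-Bu, THF, −78 to −45 °C; (+)-Ipc2BOMe, −78 °C; BF3·OEt2; then 1, −78 °C; NaOH, H2O2, rt
Reagents that add atoms: none
Why: Asymmetric crotylboration through a closed chair transition state: the Z geometry of the crotylborane gives the syn relationship of oxygen and methyl, and the isopinocampheyl groups of the (−)-α-pinene series select the aldehyde face that makes C3 R (C9 of the target), C4 (C10) then being S; ynals are standard substrates for this reagent class.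

Step 2
Reactants: 4 (3R,4S)-4-methyl-1-(trimethylsilyl)hex-5-en-1-yn-3-ol
Product: 5 [(3R,4S)-3-(benzyloxy)-4-methylhex-5-en-1-yn-1-yl]trimethylsilane
Conditions: BnOC(=NH)CCl3, TfOH (5 mol %), CH2Cl2/cyclohexane, 0 °C to rt
Reagents that add atoms: benzyl 2,2,2-trichloroacetimidate, N=C(OCc1ccccc1)C(Cl)(Cl)Cl
Why: Acid-catalysed O-benzylation with the trichloroacetimidate avoids an alkoxide that could attack the C–Si bond; the ether is installed while C12 is still an alkene carbon, so no γ-lactone can form later.

Step 3
Reactants: 5 [(3R,4S)-3-(benzyloxy)-4-methylhex-5-en-1-yn-1-yl]trimethylsilane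
Product: 7 (3S,4R)-4-(benzyloxy)-3-methyl-6-(trimethylsilyl)hex-5-yn-1-ol, via alkylborane 6 (not isolated)
Conditions: 9-BBN, THF, 0 °C to rt; then H2O2, aq. NaOAc, 0 °C to rt
Reagents that add atoms: hydrogen peroxide, OO
Why: Anti-Markovnikov hydroboration–oxidation; 9-BBN should select the monosubstituted alkene over the hindered silylalkyne, and the buffered peroxide work-up spares the C–Si bond.

Step 4
Reactants: 7 (3S,4R)-4-(benzyloxy)-3-methyl-6-(trimethylsilyl)hex-5-yn-1-ol
Product: 9 (3S,4R)-4-(benzyloxy)-3-methyl-6-(trimethylsilyl)hex-5-ynoic acid, via aldehyde 8 (not isolated)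
Conditions: TEMPO (10 mol %), NaClO2, NaOCl (cat.), MeCN/phosphate buffer pH 6.7, 35 °C
Reagents that add atoms: sodium chlorite, [Na+].[O-]Cl=O
Why: Oxoammonium oxidation of the primary alcohol to the aldehyde and chlorite oxidation of the aldehyde to the acid in one pot; the methyl-bearing centre is β to the new carbonyl and cannot epimerise, and the benzyl ether and the silylalkyne are inert.

Step 5
Reactants: 9 (3S,4R)-4-(benzyloxy)-3-methyl-6-(trimethylsilyl)hex-5-ynoic acid
Product: 10 benzyl (3S,4R)-4-(benzyloxy)-3-methyl-6-(trimethylsilyl)hex-5-ynoate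
Conditions: BnBr, K2CO3, DMF, rt
Reagents that add atoms: benzyl bromide, BrCc1ccccc1
Why: SN2 alkylation of the carboxylate under mild base; no alcohol is present, so the silylalkyne is not cleaved.

Step 6
Reactants: 10 benzyl (3S,4R)-4-(benzyloxy)-3-methyl-6-(trimethylsilyl)hex-5-ynoate
Product: 11 benzyl (3S,4R)-4-(benzyloxy)-6-bromo-3-methylhex-5-ynoate
Conditions: NBS (1.2 equiv), AgNO3 (10 mol %), acetone, rt, dark
Reagents that add atoms: N-bromosuccinimide, O=C1CCC(=O)N1Br
Why: Silver-catalysed bromodesilylation: AgNO3 activates the alkynylsilane towards electrophilic bromine and gives the 1-bromoalkyne directly.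

Step 7
Reactants: 11 benzyl (3S,4R)-4-(benzyloxy)-6-bromo-3-methylhex-5-ynoate
Product: 12 6-benzyl 1-methyl (3R,4S)-3-(benzyloxy)-4-methyl-2-oxohexanedioate
Conditions: KMnO4, NaHCO3, MgSO4, MeOH/H2O, 0 °C
Reagents that add atoms: potassium permanganate, [K+].[O-][Mn](=O)(=O)=O; methanol, CO
Why: Permanganate oxidation of a 1-bromoalkyne to the 1,2-dicarbonyl level with capture of the acyl carbon by methanol should give the methyl 2-oxo ester in one step; the bicarbonate/MgSO4 buffer keeps the medium near neutral, so the enolisable C3 is not epimerised.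

Step 8
Reactants: 12 6-benzyl 1-methyl (3R,4S)-3-(benzyloxy)-4-methyl-2-oxohexanedioate; 13 (E)-1-methoxy-3-(trimethylsilyloxy)buta-1,3-diene
Product: 15 methyl (2S)-2-[(1R,2S)-1,4-bis(benzyloxy)-2-methyl-4-oxobutyl]-4-oxo-3,4-dihydro-2H-pyran-2-carboxylate, via silyloxy dihydropyran 14 (not isolated)
Conditions: Cu(OTf)2 (10 mol %), (R,R)-t-Bu-box (11 mol %), CH2Cl2, −40 °C to rt; then TFA (cat.), CH2Cl2, 0 °C
Reagents that add atoms: none
Why: Catalytic asymmetric hetero-Diels–Alder reaction of a 2-oxo ester (a stepwise aldol–cyclisation leads to the same product): the 1,2-dicarbonyl unit chelates divalent copper in a square-planar complex, the tert-butyl groups of the (R,R) ligand shield one face, and the diene terminus should add to the re face of the ketone, which makes C2 S (the (S,S) ligand directs simple 2-oxo esters to the opposite face); TFA then eliminates methanol and the silyl group.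

Step 9
Reactants: 16 1-(2,6-dihydroxyphenyl)ethanone; 17 dimethyl oxalate
Product: 19 methyl 5-hydroxy-4-oxo-4H-chromene-2-carboxylate, via diketo ester 18 (not isolated)
Conditions: NaOMe, MeOH, reflux; then conc. HCl, MeOH, reflux
Reagents that add atoms: none
Why: Claisen condensation of the methyl ketone with the oxalate, then acid-catalysed cyclodehydration of the 2,4-dioxo ester onto one of the two equivalent phenols (chromone synthesis); the other phenol remains as the chelated 5-OH.

Step 10
Reactants: 19 methyl 5-hydroxy-4-oxo-4H-chromene-2-carboxylate; 20 4-methylfuran-2(5H)-one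
Product: 21 methyl (2S)-5-hydroxy-2-[(2R)-3-methyl-5-oxo-2,5-dihydrofuran-2-yl]-4-oxo-3,4-dihydro-2H-chromene-2-carboxylate
Conditions: Sc(OTf)3 (10 mol %), chiral N,N'-dioxide ligand (amino-acid-derived, 10 mol %), Et3N (20 mol %), CH2Cl2, 0 °C to rt
Reagents that add atoms: none
Why: Catalytic enantioselective vinylogous Michael addition of a butenolide to a 2-alkoxycarbonylchromone: the trivalent scandium complex binds the 5-hydroxy-4-oxo unit, the amine generates the dienolate, and C5 of the furanone attacks C2 of the chromone; the ligand should control the face at C2 (S) and the compact approach of the two rings should set C9 (R), any minor epimer being removed by chromatography.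

Step 11
Reactants: 21 methyl (2S)-5-hydroxy-2-[(2R)-3-methyl-5-oxo-2,5-dihydrofuran-2-yl]-4-oxo-3,4-dihydro-2H-chromene-2-carboxylate
Product: 22 methyl (2S)-5-hydroxy-2-[(2R,3S)-3-methyl-5-oxooxolan-2-yl]-4-oxo-3,4-dihydro-2H-chromene-2-carboxylate
Conditions: H2 (1 atm), Pd/C, EtOAc, rt
Reagents that add atoms: none
Why: Heterogeneous hydrogenation of the trisubstituted butenolide alkene: hydrogen should add to the face opposite the bulky quaternary substituent on C9, which places the methyl group cis to it and makes C10 S; the chelated aryl ketone is not reduced at 1 atm.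

Step 12
Reactants: 22 methyl (2S)-5-hydroxy-2-[(2R,3S)-3-methyl-5-oxooxolan-2-yl]-4-oxo-3,4-dihydro-2H-chromene-2-carboxylate
Product: 23 methyl (2S)-5-hydroxy-6-iodo-2-[(2R,3S)-3-methyl-5-oxooxolan-2-yl]-4-oxo-3,4-dihydro-2H-chromene-2-carboxylate
Conditions: BnMe3N·ICl2 (1.05 equiv), CaCO3, CH2Cl2/MeOH, rt
Reagents that add atoms: benzyltrimethylammonium dichloroiodate, C[N+](C)(C)Cc1ccccc1.Cl[I-]Cl
Why: Electrophilic aromatic iodination steered by the free chelated phenol: in 5-hydroxy-4-oxobenzopyrans the position ortho to the phenol (C6, also para to O1) is the innate site of halogenation; CaCO3 takes up the HCl, so the medium stays near neutral.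

Step 13
Reactants: 23 methyl (2S)-5-hydroxy-6-iodo-2-[(2R,3S)-3-methyl-5-oxooxolan-2-yl]-4-oxo-3,4-dihydro-2H-chromene-2-carboxylate
Product: 24 methyl (2S)-5-[(tert-butyldimethylsilyl)oxy]-6-iodo-2-[(2R,3S)-3-methyl-5-oxooxolan-2-yl]-4-oxo-3,4-dihydro-2H-chromene-2-carboxylate
Conditions: t-BuMe2SiOTf, 2,6-lutidine, CH2Cl2, −78 to 0 °C
Reagents that add atoms: tert-butyldimethylsilyl triflate, CC(C)(C)[Si](C)(C)OS(=O)(=O)C(F)(F)F
Why: Silylation of the hindered, chelated phenol needs the silyl triflate; at this stage any enol silane formed at C4 is simply hydrolysed on work-up, which is why the phenol is capped before the acid-labile diene is introduced.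

Step 14
Reactants: 24 methyl (2S)-5-[(tert-butyldimethylsilyl)oxy]-6-iodo-2-[(2R,3S)-3-methyl-5-oxooxolan-2-yl]-4-oxo-3,4-dihydro-2H-chromene-2-carboxylate
Product: 25 methyl (2S)-5-[(tert-butyldimethylsilyl)oxy]-2-[(2R,3S)-3-methyl-5-oxooxolan-2-yl]-4-oxo-6-(trimethylstannyl)-3,4-dihydro-2H-chromene-2-carboxylate
Conditions: Me3SnSnMe3 (1.5 equiv), Pd(PPh3)4 (5 mol %), toluene, 100 °C
Reagents that add atoms: hexamethylditin, C[Sn](C)(C)[Sn](C)(C)C
Why: Palladium-catalysed stannylation of the aryl iodide (oxidative addition to zerovalent palladium, Sn–Sn transmetallation, reductive elimination) under neutral conditions; no base touches the chromanone.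

Step 15
Reactants: 26 (E)-but-2-enal
Product: 28 (Z)-2-bromobut-2-enal, via dibromide 27 (not isolated)
Conditions: Br2, CH2Cl2, 0 °C; then Et3N, 0 °C to rt
Reagents that add atoms: bromine, BrBr
Why: Bromine addition to the enal and dehydrobromination of the 2,3-dibromide by the amine give the α-bromo enal with bromine cis to methyl.

Step 16
Reactants: 28 (Z)-2-bromobut-2-enal
Product: 29 tert-butyl{[(1Z)-2-bromobuta-1,3-dien-1-yl]oxy}dimethylsilane
Conditions: t-BuMe2SiOTf, Et3N, Et2O, 0 °C to rt
Reagents that add atoms: tert-butyldimethylsilyl triflate, CC(C)(C)[Si](C)(C)OS(=O)(=O)C(F)(F)F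
Why: Soft enolisation: O-silylation of the aldehyde and γ-deprotonation by the amine give the silyl dienol ether; reaction through the s-trans enal places the silyloxy group trans to the vinyl group.

Step 17
Reactants: 25 methyl (2S)-5-[(tert-butyldimethylsilyl)oxy]-2-[(2R,3S)-3-methyl-5-oxooxolan-2-yl]-4-oxo-6-(trimethylstannyl)-3,4-dihydro-2H-chromene-2-carboxylate; 29 tert-butyl{[(1Z)-2-bromobuta-1,3-dien-1-yl]oxy}dimethylsilane
Product: 30 methyl (2S)-5-[(tert-butyldimethylsilyl)oxy]-6-{(1Z)-1-[(tert-butyldimethylsilyl)oxy]buta-1,3-dien-2-yl}-2-[(2R,3S)-3-methyl-5-oxooxolan-2-yl]-4-oxo-3,4-dihydro-2H-chromene-2-carboxylate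
Conditions: Pd(PPh3)4 (10 mol %), Cu(O2CC4H3S) (copper thiophene-2-carboxylate, 1.5 equiv), NMP, rt to 40 °C
Reagents that add atoms: none
Why: Copper-assisted Stille coupling of the arylstannane with the alkenyl bromide, with retention of the alkene geometry; the conditions are neutral and free of fluoride, so both silyl ethers, the lactone and C2 should survive, and the chromanone ketone never meets silyl triflate and amine.

Step 18
Reactants: 15 methyl (2S)-2-[(1R,2S)-1,4-bis(benzyloxy)-2-methyl-4-oxobutyl]-4-oxo-3,4-dihydro-2H-pyran-2-carboxylate; 30 methyl (2S)-5-[(tert-butyldimethylsilyl)oxy]-6-{(1Z)-1-[(tert-butyldimethylsilyl)oxy]buta-1,3-dien-2-yl}-2-[(2R,3S)-3-methyl-5-oxooxolan-2-yl]-4-oxo-3,4-dihydro-2H-chromene-2-carboxylate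
Product: 32 methyl (2S)-2-[(1R,2S)-1,4-bis(benzyloxy)-2-methyl-4-oxobutyl]-5-[(tert-butyldimethylsilyl)oxy]-6-{(2S)-5-[(tert-butyldimethylsilyl)oxy]-2-(methoxycarbonyl)-2-[(2R,3S)-3-methyl-5-oxooxolan-2-yl]-4-oxo-3,4-dihydro-2H-chromen-6-yl}-4-oxo-3,4-dihydro-2H-chromene-2-carboxylate, via cycloadduct 31 (not isolated)
Conditions: t-BuMe2SiOTf (0.3 equiv), 2,6-di-tert-butyl-4-methylpyridine (0.3 equiv), CH2Cl2, −78 to −40 °C; pyridine quench, evaporate; DDQ (2.5 equiv), 1,4-dioxane, rt to 50 °C
Reagents that add atoms: none
Why: Proposed new method: the silyl triflate silylates the C4 carbonyl of 15 and turns the vinylogous ester into a 4-silyloxy oxocarbenium ion whose electrophilic carbon is C8a, and the terminal CH2 of the silyl dienol ether of 30 (its γ-carbon, the future C8) adds there in a vinylogous Mukaiyama–Michael step, the regiochemistry being fixed by the matching polarity of the partners and by the aryl group that blocks the α-carbon of the diene. The C4 enol silane so formed then attacks the O-silylated aldehyde carbon C5 through C4a in an intramolecular Mukaiyama aldol step, a 6-(enolexo)-exo-trig closure of ring A that the s-cis conformer of the 2-aryl diene allows because it leaves C5 and C8 cis on the C6=C7 bond; silyl transfer regenerates the triflate, so a substoichiometric amount suffices, and the hindered pyridine removes adventitious acid that would hydrolyse the dienol ether. The closest known reaction types are silyl-triflate-promoted conjugate additions of enol silanes to 2,3-dihydro-4H-pyran-4-ones and Lewis-acid Diels–Alder reactions of 1-silyloxydienes with β-alkoxy enones, each followed by DDQ dehydrogenation. Cycloadduct 31 has new stereocentres at C4a, C5 and C8a, set by the resident C2 centre and the mode of approach, but all three become sp2, so no lasting stereocentre is created and their configuration is irrelevant. DDQ should remove hydride first from the allylic C5–H or C8–H and then from the resulting dienol ether, four hydrogens in all, and the quaternary C2 and C2' centres exclude over-oxidation to chromones. The step needs conjugate rather than carbonyl attack on the cation and retention of the C5 oxygen (no β-elimination of silanol before dehydrogenation); the first is secured by the unsubstituted cationic C8a, the second by low temperature, little triflate and immediate oxidation, and loss of the C5 silyl group alone is harmless because step 19 removes it anyway.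

Step 19
Reactants: 32 methyl (2S)-2-[(1R,2S)-1,4-bis(benzyloxy)-2-methyl-4-oxobutyl]-5-[(tert-butyldimethylsilyl)oxy]-6-{(2S)-5-[(tert-butyldimethylsilyl)oxy]-2-(methoxycarbonyl)-2-[(2R,3S)-3-methyl-5-oxooxolan-2-yl]-4-oxo-3,4-dihydro-2H-chromen-6-yl}-4-oxo-3,4-dihydro-2H-chromene-2-carboxylate
Product: 33 methyl (2S)-2-[(1R,2S)-1,4-bis(benzyloxy)-2-methyl-4-oxobutyl]-5-hydroxy-6-{(2S)-5-hydroxy-2-(methoxycarbonyl)-2-[(2R,3S)-3-methyl-5-oxooxolan-2-yl]-4-oxo-3,4-dihydro-2H-chromen-6-yl}-4-oxo-3,4-dihydro-2H-chromene-2-carboxylate
Conditions: HF·pyridine, pyridine, THF, 0 °C to rt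
Reagents that add atoms: none
Why: Fluoride cleavage of the two aryl silyl ethers; the pyridine buffer keeps the medium non-basic, so retro-oxa-Michael opening is not possible, and the benzyl groups stay.

Step 20
Reactants: 33 methyl (2S)-2-[(1R,2S)-1,4-bis(benzyloxy)-2-methyl-4-oxobutyl]-5-hydroxy-6-{(2S)-5-hydroxy-2-(methoxycarbonyl)-2-[(2R,3S)-3-methyl-5-oxooxolan-2-yl]-4-oxo-3,4-dihydro-2H-chromen-6-yl}-4-oxo-3,4-dihydro-2H-chromene-2-carboxylate
Product: 34 (3S,4R)-4-hydroxy-4-[(2S)-5-hydroxy-6-{(2S)-5-hydroxy-2-(methoxycarbonyl)-2-[(2R,3S)-3-methyl-5-oxooxolan-2-yl]-4-oxo-3,4-dihydro-2H-chromen-6-yl}-2-(methoxycarbonyl)-4-oxo-3,4-dihydro-2H-chromen-2-yl]-3-methylbutanoic acid (CNP0517857.1)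
Conditions: H2 (1 atm), Pd(OH)2/C, EtOAc, rt
Reagents that add atoms: none
Why: Hydrogenolysis of the benzyl ether and the benzyl ester in one neutral operation releases the C9 hydroxyl and the C12 acid together, so no hydroxy ester capable of fast lactonisation is ever present; filtration and evaporation without acid or heat should give the target.

## Compound list

1 | 3-(trimethylsilyl)prop-2-ynal | C[Si](C)(C)C#CC=O | starting material
2 | (Z)-but-2-ene | C/C=C\C | starting material
3 | bis(isopinocampheyl)borinate of 4 (O-boryl ether, (−)-α-pinene series) | C[Si](C)(C)C#C[C@H](OB([C@H]1C[C@H]2C[C@@H]([C@@H]1C)C2(C)C)[C@H]1C[C@H]2C[C@@H]([C@@H]1C)C2(C)C)[C@@H](C)C=C | intermediate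
4 | (3R,4S)-4-methyl-1-(trimethylsilyl)hex-5-en-1-yn-3-ol | C[Si](C)(C)C#C[C@H](O)[C@@H](C)C=C | intermediate
5 | [(3R,4S)-3-(benzyloxy)-4-methylhex-5-en-1-yn-1-yl]trimethylsilane | C[Si](C)(C)C#C[C@H](OCc1ccccc1)[C@@H](C)C=C | intermediate
6 | 9-[(3S,4R)-4-(benzyloxy)-3-methyl-6-(trimethylsilyl)hex-5-yn-1-yl]-9-borabicyclo[3.3.1]nonane | C[Si](C)(C)C#C[C@H](OCc1ccccc1)[C@@H](C)CCB1C2CCCC1CCC2 | intermediate
7 | (3S,4R)-4-(benzyloxy)-3-methyl-6-(trimethylsilyl)hex-5-yn-1-ol | C[Si](C)(C)C#C[C@H](OCc1ccccc1)[C@@H](C)CCO | intermediate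
8 | (3S,4R)-4-(benzyloxy)-3-methyl-6-(trimethylsilyl)hex-5-ynal | C[Si](C)(C)C#C[C@H](OCc1ccccc1)[C@@H](C)CC=O | intermediate
9 | (3S,4R)-4-(benzyloxy)-3-methyl-6-(trimethylsilyl)hex-5-ynoic acid | C[Si](C)(C)C#C[C@H](OCc1ccccc1)[C@@H](C)CC(=O)O | intermediate
10 | benzyl (3S,4R)-4-(benzyloxy)-3-methyl-6-(trimethylsilyl)hex-5-ynoate | C[Si](C)(C)C#C[C@H](OCc1ccccc1)[C@@H](C)CC(=O)OCc1ccccc1 | intermediate
11 | benzyl (3S,4R)-4-(benzyloxy)-6-bromo-3-methylhex-5-ynoate | BrC#C[C@H](OCc1ccccc1)[C@@H](C)CC(=O)OCc1ccccc1 | intermediate
12 | 6-benzyl 1-methyl (3R,4S)-3-(benzyloxy)-4-methyl-2-oxohexanedioate | COC(=O)C(=O)[C@H](OCc1ccccc1)[C@@H](C)CC(=O)OCc1ccccc1 | intermediate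
13 | (E)-1-methoxy-3-(trimethylsilyloxy)buta-1,3-diene | CO/C=C/C(=C)O[Si](C)(C)C | starting material
14 | methyl (2S)-2-[(1R,2S)-1,4-bis(benzyloxy)-2-methyl-4-oxobutyl]-6-methoxy-4-(trimethylsilyloxy)-3,6-dihydro-2H-pyran-2-carboxylate (C6 epimers) | COC(=O)[C@@]1([C@H](OCc2ccccc2)[C@@H](C)CC(=O)OCc2ccccc2)CC(O[Si](C)(C)C)=CC(OC)O1 | intermediate
15 | methyl (2S)-2-[(1R,2S)-1,4-bis(benzyloxy)-2-methyl-4-oxobutyl]-4-oxo-3,4-dihydro-2H-pyran-2-carboxylate | COC(=O)[C@@]1([C@H](OCc2ccccc2)[C@@H](C)CC(=O)OCc2ccccc2)CC(=O)C=CO1 | intermediate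
16 | 1-(2,6-dihydroxyphenyl)ethanone | CC(=O)c1c(O)cccc1O | starting material
17 | dimethyl oxalate | COC(=O)C(=O)OC | starting material
18 | methyl 4-(2,6-dihydroxyphenyl)-2,4-dioxobutanoate | COC(=O)C(=O)CC(=O)c1c(O)cccc1O | intermediate
19 | methyl 5-hydroxy-4-oxo-4H-chromene-2-carboxylate | COC(=O)c1cc(=O)c2c(O)cccc2o1 | intermediate
20 | 4-methylfuran-2(5H)-one | CC1=CC(=O)OC1 | starting material
21 | methyl (2S)-5-hydroxy-2-[(2R)-3-methyl-5-oxo-2,5-dihydrofuran-2-yl]-4-oxo-3,4-dihydro-2H-chromene-2-carboxylate | COC(=O)[C@@]1([C@@H]2OC(=O)C=C2C)CC(=O)c2c(O)cccc2O1 | intermediate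
22 | methyl (2S)-5-hydroxy-2-[(2R,3S)-3-methyl-5-oxooxolan-2-yl]-4-oxo-3,4-dihydro-2H-chromene-2-carboxylate | COC(=O)[C@@]1([C@@H]2OC(=O)C[C@@H]2C)CC(=O)c2c(O)cccc2O1 | intermediate
23 | methyl (2S)-5-hydroxy-6-iodo-2-[(2R,3S)-3-methyl-5-oxooxolan-2-yl]-4-oxo-3,4-dihydro-2H-chromene-2-carboxylate | COC(=O)[C@@]1([C@@H]2OC(=O)C[C@@H]2C)CC(=O)c2c(O)c(I)ccc2O1 | intermediate
24 | methyl (2S)-5-[(tert-butyldimethylsilyl)oxy]-6-iodo-2-[(2R,3S)-3-methyl-5-oxooxolan-2-yl]-4-oxo-3,4-dihydro-2H-chromene-2-carboxylate | COC(=O)[C@@]1([C@@H]2OC(=O)C[C@@H]2C)CC(=O)c2c(O[Si](C)(C)C(C)(C)C)c(I)ccc2O1 | intermediate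
25 | methyl (2S)-5-[(tert-butyldimethylsilyl)oxy]-2-[(2R,3S)-3-methyl-5-oxooxolan-2-yl]-4-oxo-6-(trimethylstannyl)-3,4-dihydro-2H-chromene-2-carboxylate | COC(=O)[C@@]1([C@@H]2OC(=O)C[C@@H]2C)CC(=O)c2c(O[Si](C)(C)C(C)(C)C)c([Sn](C)(C)C)ccc2O1 | intermediate
26 | (E)-but-2-enal | C/C=C/C=O | starting material
27 | 2,3-dibromobutanal (racemic) | CC(Br)C(Br)C=O | intermediate
28 | (Z)-2-bromobut-2-enal | C/C=C(\Br)C=O | intermediate
29 | tert-butyl{[(1Z)-2-bromobuta-1,3-dien-1-yl]oxy}dimethylsilane | C=C/C(Br)=C/O[Si](C)(C)C(C)(C)C | intermediate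
30 | methyl (2S)-5-[(tert-butyldimethylsilyl)oxy]-6-{(1Z)-1-[(tert-butyldimethylsilyl)oxy]buta-1,3-dien-2-yl}-2-[(2R,3S)-3-methyl-5-oxooxolan-2-yl]-4-oxo-3,4-dihydro-2H-chromene-2-carboxylate | C=C/C(=C/O[Si](C)(C)C(C)(C)C)c1ccc2c(c1O[Si](C)(C)C(C)(C)C)C(=O)C[C@@](C(=O)OC)([C@@H]1OC(=O)C[C@@H]1C)O2 | intermediate
31 | 4a,5,8,8a-tetrahydro cycloadduct of 15 and 30 (5-silyloxy, C6=C7 alkene; epimers at C4a, C5 and C8a) | COC(=O)[C@@]1([C@H](OCc2ccccc2)[C@@H](C)CC(=O)OCc2ccccc2)CC(=O)C2C(O[Si](C)(C)C(C)(C)C)C(c3ccc4c(c3O[Si](C)(C)C(C)(C)C)C(=O)C[C@@](C(=O)OC)([C@@H]3OC(=O)C[C@@H]3C)O4)=CCC2O1 | intermediate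
32 | fully protected heterodimer (5,5'-bis-silyl ether, O9-benzyl ether, C12 benzyl ester; systematic name in step 18) | COC(=O)[C@@]1([C@H](OCc2ccccc2)[C@@H](C)CC(=O)OCc2ccccc2)CC(=O)c2c(ccc(-c3ccc4c(c3O[Si](C)(C)C(C)(C)C)C(=O)C[C@@](C(=O)OC)([C@@H]3OC(=O)C[C@@H]3C)O4)c2O[Si](C)(C)C(C)(C)C)O1 | intermediate
33 | O9-benzyl ether C12 benzyl ester of the target (both phenols free; systematic name in step 19) | COC(=O)[C@@]1([C@H](OCc2ccccc2)[C@@H](C)CC(=O)OCc2ccccc2)CC(=O)c2c(ccc(-c3ccc4c(c3O)C(=O)C[C@@](C(=O)OC)([C@@H]3OC(=O)C[C@@H]3C)O4)c2O)O1 | intermediate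
34 | CNP0517857.1, (3S,4R)-4-hydroxy-4-[(2S)-5-hydroxy-6-{(2S)-5-hydroxy-2-(methoxycarbonyl)-2-[(2R,3S)-3-methyl-5-oxooxolan-2-yl]-4-oxo-3,4-dihydro-2H-chromen-6-yl}-2-(methoxycarbonyl)-4-oxo-3,4-dihydro-2H-chromen-2-yl]-3-methylbutanoic acid | COC(=O)[C@@]1([C@H](O)[C@@H](C)CC(=O)O)CC(=O)c2c(ccc(-c3ccc4c(c3O)C(=O)C[C@@](C(=O)OC)([C@@H]3OC(=O)C[C@@H]3C)O4)c2O)O1 | target

## Step count and risks

Total step count: 20. Longest linear sequence: 11 steps (steps 1 to 8, then 18 to 20). The lactone branch is steps 9 to 14 and 17; steps 15 and 16 prepare the four-carbon coupling partner.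

Step 18 (key step, proposed new method) is the least certain. Likely failures are:
- β-elimination of silanol from the aldol-type adduct before dehydrogenation, which would lose the C5 oxygen;
- arrest at the Michael stage without ring closure;
- hydrolysis of the dienol ether by traces of acid;
- slow oxidation of the benzyl ether by DDQ if heating is needed.

The fallback uses only known reaction types, abandons the benzannulation and joins two complete chromanones by a biaryl coupling. It sets out from 12 and returns at 32. Commercial 1-(2-fluoro-6-hydroxyphenyl)ethanone is protected (MOMCl, i-Pr2NEt) as 1-[2-fluoro-6-(methoxymethoxy)phenyl]ethanone F1 and converted (TMSOTf, Et3N) into its trimethylsilyl enol ether F2. A Mukaiyama aldol addition of F2 to 12 under Cu(OTf)2/(R,R)-t-Bu-box, with the same chelate and the same ketone face as in step 8, gives the tertiary aldol F3. Cs2CO3 in DMF closes the pyranone ring by intramolecular SNAr displacement of the ortho fluoride to give the chromanone methoxymethyl ether F4, and HCl in MeOH frees the phenol F5. Iodination as in step 12 gives the 6-iodide F6 and silylation as in step 13 the silyl ether F7. Stille coupling of F7 with 25 (Pd(PPh3)4, copper thiophene-2-carboxylate, NMP) gives 32.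

Step 10. Facial control by the catalyst may be poor, the wrong C2/C9 relationship may be favoured, or the chelating 5-hydroxy ketone of the product may inhibit turnover.

Step 8. The resident C9 centre may oppose the catalyst, or the benzyloxy group may compete as a second chelating site, so that face selectivity at the ketone is eroded; the branched ketone may also react slowly or enolise at C3. The fallback sets out from 12 and 13 and returns at 15. A Mukaiyama aldol addition of 13 to 12 mediated by MgBr2·OEt2 at −78 °C is stopped at the open-chain vinylogous ester aldol F8. Its C2 epimers are diastereomers and are separated by chromatography, and the 2S epimer is cyclised with TFA to 15.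

Step 12. Substitution may occur in part at C8 or twice, so regiocontrol is not guaranteed. The fallback installs the four-carbon unit by a rearrangement that can only reach C6; it sets out from 22, bypasses steps 12 to 17 and returns at 30.
- Mitsunobu etherification of 22 with commercial (Z)-4-(tert-butyldimethylsilyloxy)but-2-en-1-ol gives the allyl aryl ether F9.
- Heating in N,N-diethylaniline at about 180 °C effects the aromatic Claisen rearrangement to the 6-substituted phenol F10.
- Silylation (t-BuMe2SiOTf, 2,6-lutidine) gives the bis-silyl ether F11.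
- Methanolysis of the primary silyl ether (camphorsulfonic acid, MeOH) gives the alcohol F12.
- Oxidation (DMP, NaHCO3) gives the α-aryl β,γ-unsaturated aldehyde F13.
- The doubly activated α-hydrogen of F13 allows selective silylation (t-BuMe2SiOTf, Et3N, −78 °C) to 30.

Step 17. Protodestannylation, slow oxidative addition of the electron-rich alkenyl bromide or hydrolysis of the dienol ether may intervene. The fallback sets out from 25 and 28 and returns at 30. Stille coupling of 25 with 28 (Pd2(dba)3, AsPh3, DMF, rt) gives the aryl enal F14. γ-Deprotonation and silylation (t-BuMe2SiOTf, 1.05 equiv, Et3N, −78 to −40 °C) then give 30, with the peri-silyloxy group relied on to keep the C4 ketone from silylating.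

## Further compounds

F1 | step 18 | 1-[2-fluoro-6-(methoxymethoxy)phenyl]ethanone | CC(=O)c1c(F)cccc1OCOC
F2 | step 18 | ({1-[2-fluoro-6-(methoxymethoxy)phenyl]ethenyl}oxy)trimethylsilane | C=C(O[Si](C)(C)C)c1c(F)cccc1OCOC
F3 | step 18 | 6-benzyl 1-methyl (2S,3R,4S)-3-(benzyloxy)-2-{2-[2-fluoro-6-(methoxymethoxy)phenyl]-2-oxoethyl}-2-hydroxy-4-methylhexanedioate | COC(=O)[C@@](O)([C@H](OCc1ccccc1)[C@@H](C)CC(=O)OCc1ccccc1)CC(=O)c1c(F)cccc1OCOC
F4 | step 18 | methyl (2S)-2-[(1R,2S)-1,4-bis(benzyloxy)-2-methyl-4-oxobutyl]-5-(methoxymethoxy)-4-oxo-3,4-dihydro-2H-chromene-2-carboxylate | COC(=O)[C@@]1([C@H](OCc2ccccc2)[C@@H](C)CC(=O)OCc2ccccc2)CC(=O)c2c(OCOC)cccc2O1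
F5 | step 18 | methyl (2S)-2-[(1R,2S)-1,4-bis(benzyloxy)-2-methyl-4-oxobutyl]-5-hydroxy-4-oxo-3,4-dihydro-2H-chromene-2-carboxylate | COC(=O)[C@@]1([C@H](OCc2ccccc2)[C@@H](C)CC(=O)OCc2ccccc2)CC(=O)c2c(O)cccc2O1
F6 | step 18 | methyl (2S)-2-[(1R,2S)-1,4-bis(benzyloxy)-2-methyl-4-oxobutyl]-5-hydroxy-6-iodo-4-oxo-3,4-dihydro-2H-chromene-2-carboxylate | COC(=O)[C@@]1([C@H](OCc2ccccc2)[C@@H](C)CC(=O)OCc2ccccc2)CC(=O)c2c(O)c(I)ccc2O1
F7 | step 18 | methyl (2S)-2-[(1R,2S)-1,4-bis(benzyloxy)-2-methyl-4-oxobutyl]-5-[(tert-butyldimethylsilyl)oxy]-6-iodo-4-oxo-3,4-dihydro-2H-chromene-2-carboxylate | COC(=O)[C@@]1([C@H](OCc2ccccc2)[C@@H](C)CC(=O)OCc2ccccc2)CC(=O)c2c(O[Si](C)(C)C(C)(C)C)c(I)ccc2O1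
F8 | step 8 | 6-benzyl 1-methyl (2S,3R,4S)-3-(benzyloxy)-2-hydroxy-2-[(3E)-4-methoxy-2-oxobut-3-en-1-yl]-4-methylhexanedioate | CO/C=C/C(=O)C[C@@](O)(C(=O)OC)[C@H](OCc1ccccc1)[C@@H](C)CC(=O)OCc1ccccc1
F9 | step 12 | methyl (2S)-5-{[(2Z)-4-(tert-butyldimethylsilyloxy)but-2-en-1-yl]oxy}-2-[(2R,3S)-3-methyl-5-oxooxolan-2-yl]-4-oxo-3,4-dihydro-2H-chromene-2-carboxylate | COC(=O)[C@@]1([C@@H]2OC(=O)C[C@@H]2C)CC(=O)c2c(OC/C=C\CO[Si](C)(C)C(C)(C)C)cccc2O1
F10 | step 12 | methyl (2S)-6-[1-(tert-butyldimethylsilyloxy)but-3-en-2-yl]-5-hydroxy-2-[(2R,3S)-3-methyl-5-oxooxolan-2-yl]-4-oxo-3,4-dihydro-2H-chromene-2-carboxylate (epimers at the new benzylic centre) | COC(=O)[C@@]1([C@@H]2OC(=O)C[C@@H]2C)CC(=O)c2c(O)c(C(CO[Si](C)(C)C(C)(C)C)C=C)ccc2O1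
F11 | step 12 | methyl (2S)-5-[(tert-butyldimethylsilyl)oxy]-6-[1-(tert-butyldimethylsilyloxy)but-3-en-2-yl]-2-[(2R,3S)-3-methyl-5-oxooxolan-2-yl]-4-oxo-3,4-dihydro-2H-chromene-2-carboxylate (epimers) | COC(=O)[C@@]1([C@@H]2OC(=O)C[C@@H]2C)CC(=O)c2c(O[Si](C)(C)C(C)(C)C)c(C(CO[Si](C)(C)C(C)(C)C)C=C)ccc2O1
F12 | step 12 | methyl (2S)-5-[(tert-butyldimethylsilyl)oxy]-6-(1-hydroxybut-3-en-2-yl)-2-[(2R,3S)-3-methyl-5-oxooxolan-2-yl]-4-oxo-3,4-dihydro-2H-chromene-2-carboxylate (epimers) | COC(=O)[C@@]1([C@@H]2OC(=O)C[C@@H]2C)CC(=O)c2c(O[Si](C)(C)C(C)(C)C)c(C(CO)C=C)ccc2O1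
F13 | step 12 | methyl (2S)-5-[(tert-butyldimethylsilyl)oxy]-2-[(2R,3S)-3-methyl-5-oxooxolan-2-yl]-4-oxo-6-(1-oxobut-3-en-2-yl)-3,4-dihydro-2H-chromene-2-carboxylate (epimers) | COC(=O)[C@@]1([C@@H]2OC(=O)C[C@@H]2C)CC(=O)c2c(O[Si](C)(C)C(C)(C)C)c(C(C=O)C=C)ccc2O1
F14 | step 17 | methyl (2S)-5-[(tert-butyldimethylsilyl)oxy]-2-[(2R,3S)-3-methyl-5-oxooxolan-2-yl]-4-oxo-6-[(2E)-1-oxobut-2-en-2-yl]-3,4-dihydro-2H-chromene-2-carboxylate | C/C=C(/C=O)c1ccc2c(c1O[Si](C)(C)C(C)(C)C)C(=O)C[C@@](C(=O)OC)([C@@H]1OC(=O)C[C@@H]1C)O2
A1 | alternative 1 | biaryl bis(β-hydroxy ketone) with both tertiary carbinols (bis-silyl ethers, fluorides and methoxymethyl ethers in place) | COC(=O)[C@@](O)([C@H](O[Si](C)(C)C(C)(C)C)[C@@H](C)CCO[Si](C)(C)C(C)(C)C)CC(=O)c1c(F)ccc(-c2ccc(F)c(C(=O)C[C@@](O)(C(=O)OC)[C@H](O[Si](C)(C)C(C)(C)C)[C@@H](C)CCO[Si](C)(C)C(C)(C)C)c2OCOC)c1OCOC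
A2 | alternative 1 | methyl (2S)-2-[(1R,2S)-1,4-bis(tert-butyldimethylsilyloxy)-2-methylbutyl]-4-oxooxetane-2-carboxylate | COC(=O)[C@@]1([C@H](O[Si](C)(C)C(C)(C)C)[C@@H](C)CCO[Si](C)(C)C(C)(C)C)CC(=O)O1
A3 | alternative 1 | 4,4'-difluoro-2,2'-bis(methoxymethoxy)-1,1'-biphenyl | COCOc1cc(F)ccc1-c1ccc(F)cc1OCOC
A4 | alternative 2 | methyl (2S)-5-hydroxy-2-[(2R,3S)-3-methyl-5-oxooxolan-2-yl]-4-oxo-3,4-dihydro-2H-chromene-2-carboxylate (same structure as 22) | COC(=O)[C@@]1([C@@H]2OC(=O)C[C@@H]2C)CC(=O)c2c(cccc2O)O1
A5 | alternative 2 | methyl 4-(2,6-dihydroxyphenyl)-2-[(2R,3S)-3-methyl-5-oxooxolan-2-yl]-4-oxobut-2-enoate (either alkene isomer) | COC(=O)C(=CC(=O)c1c(O)cccc1O)[C@@H]1OC(=O)C[C@@H]1C
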